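**Plan**
1. Retrosynthesis: the two 1,4-dioxane rings are cut first (C3–O/C4–O of unit A, C6–O/C7–O of unit B). This leaves pristimerin and two ring-A-aromatic friedelane esters (unit B, ester on C20; unit C, ester on C19). In each ester, ring D is cut at C13–C18 and C15–C16 into one common ABC tricycle and a ring-E piece.
2. Structural feature used: ring D is tied to the ABC part and to ring E only by C13–C18 and C15–C16, which lie para to each other across the quaternary C14 and C17. C15 and C16 are CH2 groups whose neighbours carry no hydrogen, so a carbonyl-derived union is clean. C27 on C13 can be an exocyclic methylene that admits a sulfonyl radical reversibly and so creates the C13 radical.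
3. Forward order: rings B and C by epoxy-polyene cyclisation (to 13); ring-E pieces 20 and 31 separately; iodide 13 lithiated once to 21, which serves both unions; ring D by a one-pot reductive hydrazone coupling and 6-exo sulfonyl-radical closure; dioxane B–C by epoxide opening and Mitsunobu closure; dioxane A–B last by o-quinone hetero-Diels–Alder reaction.
4. Stereochemistry: C8, C9, C14 from the Sharpless epoxide through a chair–chair cyclisation; C17/C20 of unit B from a desymmetrised meso diol; C17 of unit C from an asymmetric conjugate addition; C13 and C18 in the ring-D closure; C19 by enolate methylation; C6/C7 by double inversion of an α-epoxide; C3/C4 of unit A by suprafacial cycloaddition anti to the 9-methyl group.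

Key step: step 17

Remark: geranyl chloride (3), 1,4-dimethylcyclohexa-1,3-diene (14) and pristimerin (47) are taken as catalogue compounds. The third unit is built with CO2CH3 and CH3 on C19 (next to C18), as the target SMILES shows. The alkyllithium 21 is made once as a cold solution and divided by cannula between the two ring-D unions (steps 17 and 23). Friedelane numbering is used throughout.

Step 1
Reactants: 1 2,3-dimethoxytoluene
Product: 2 1-(chloromethyl)-3,4-dimethoxy-2-methylbenzene
Conditions: (CH2O)n, conc. HCl, dioxane, 23 °C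
Reagents that add atoms: formaldehyde C=O; hydrogen chloride Cl
Why: Blanc chloromethylation goes para to the conjugated 3-methoxy group (the flanked 2-methoxy group is twisted out of plane), i.e. next to the ring methyl group.

Step 2
Reactants: 2 benzyl chloride; 3 geranyl chloride
Product: 5 (E)-homogeranylarene, via benzylmagnesium chloride 4 (not isolated)
Conditions: Mg, THF, 0 °C; then 3, Li2CuCl4 (cat.), −10 °C
Reagents that add atoms: none
Why: Copper-catalysed Grignard–allyl chloride coupling joins at the primary allylic carbon and keeps the E alkene.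

Step 3
Reactants: 5 homogeranylarene
Product: 6 (2E,6E)-allylic alcohol
Conditions: SeO2 (cat.), t-BuOOH, salicylic acid (cat.), CH2Cl2, 0 °C; NaBH4 work-up
Reagents that add atoms: tert-butyl hydroperoxide CC(C)(C)OO
Why: SeO2/t-BuOOH allylic oxidation (ene reaction, then 2,3-shift) attacks the (E)-methyl group of the terminal trisubstituted alkene, so CH2OH stays trans to the chain.

Step 4
Reactants: 6 allylic alcohol
Product: 7 (2R,3R)-epoxy alcohol
Conditions: Ti(OiPr)4, D-(−)-diethyl tartrate, t-BuOOH, 4 Å MS, CH2Cl2, −20 °C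
Reagents that add atoms: tert-butyl hydroperoxide CC(C)(C)OO
Why: Sharpless asymmetric epoxidation; the D-tartrate fixes the (2R,3R) epoxide, the only source of absolute configuration for the ABC part.

Step 5
Reactants: 7 epoxy alcohol
Product: 8 epoxy silyl ether
Conditions: TBSCl, imidazole, DMF, 23 °C
Reagents that add atoms: tert-butyldimethylsilyl chloride CC(C)(C)[Si](C)(C)Cl
Why: Silylation of the primary alcohol keeps the hydroxyl from binding the Lewis acid of the next step.

Step 6
Reactants: 8 epoxy silyl ether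
Product: 9 tricyclic alcohol (8α-H, 9β-CH3, 13β-OH, 14β-CH3, 14α-CH2OTBS)
Conditions: MeAlCl2, CH2Cl2, −78 °C
Reagents that add atoms: none
Why: Epoxide-initiated cation–olefin bicyclisation with Friedel–Crafts termination para to the 3-methoxy group runs through a chair–chair transition state, so anti opening at C14 and anti addition across the E alkene set 8α-H, 9β-CH3, axial 14β-CH3 and equatorial 13β-OH from the epoxide configuration.

Step 7
Reactants: 9 tricyclic alcohol
Product: 10 13-ketone
Conditions: Dess–Martin periodinane, NaHCO3, CH2Cl2, 23 °C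
Reagents that add atoms: none
Why: Dess–Martin oxidation of a hindered secondary alcohol under neutral conditions.

Step 8
Reactants: 10 ketone
Product: 11 13-methylene silyl ether
Conditions: Ph3PCH3Br, KOtBu, PhMe, 90 °C
Reagents that add atoms: methyltriphenylphosphonium bromide C[P+](c1ccccc1)(c1ccccc1)c1ccccc1.[Br-]
Why: Wittig methylenation with the salt-free ylide at raised temperature is the usual answer to a ketone flanked by a quaternary carbon.

Step 9
Reactants: 11 silyl ether
Product: 12 primary alcohol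
Conditions: TBAF, THF, 23 °C
Reagents that add atoms: none
Why: Fluoride cleavage of the silyl ether.

Step 10
Reactants: 12 alcohol
Product: 13 ABC iodide (14α-CH2I, 13-methylene)
Conditions: I2, PPh3, imidazole, PhMe, 80 °C
Reagents that add atoms: iodine II
Why: Appel-type iodination works on a neopentyl alcohol on heating.

Step 11
Reactants: 14 1,4-dimethylcyclohexa-1,3-diene; 15 vinylene carbonate
Product: 16 meso bicyclo[2.2.2]octene carbonate
Conditions: xylene, 170 °C, sealed tube
Reagents that add atoms: none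
Why: Thermal Diels–Alder reaction of an s-cis-locked diene; the adduct is meso, and the two carbons of the new bridge are forced cis on the later ring E.

Step 12
Reactants: 16 carbonate
Product: 17 meso cis-diol
Conditions: NaOH, MeOH–H2O, 23 °C
Reagents that add atoms: none
Why: Saponification of the cyclic carbonate.

Step 13
Reactants: 17 meso diol
Product: 18 α-hydroxy ketone (single enantiomer)
Conditions: Cu(OTf)2 (cat.), (R,R)-Ph-BOX (cat.), NBS, K2CO3, CHCl3, 23 °C
Reagents that add atoms: none
Why: Copper/bis(oxazoline)-catalysed desymmetrising oxidation of a meso 1,2-diol; the ligand enantiomer decides which carbinol becomes the ketone and so fixes C17 and C20 (the antipodal ligand is used if the sense is the opposite one).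

Step 14
Reactants: 18 hydroxy ketone
Product: 19 methyl (1R,4S)-4-formyl-1,4-dimethylcyclohex-2-ene-1-carboxylate
Conditions: Pb(OAc)4, MeOH–PhH, 0 °C
Reagents that add atoms: methanol CO
Why: Criegee-type cleavage of the α-ketol in methanol gives the methyl ester from the ketone carbon and the aldehyde from the carbinol carbon; both stay cis because they were one bridge.

Step 15
Reactants: 19 aldehyde ester
Product: 20 tosylhydrazone of ring E (unit B)
Conditions: TsNHNH2, MeOH, 23 °C
Reagents that add atoms: 4-methylbenzenesulfonohydrazide Cc1ccc(cc1)S(=O)(=O)NN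
Why: Condensation of an aldehyde that has no α-hydrogen to the sulfonylhydrazone.

Step 16
Reactants: 13 ABC iodide
Product: 21 alkyllithium (14α-CH2Li), kept as a solution at −78 °C
Conditions: t-BuLi (2 equiv), Et2O–pentane, −78 °C
Reagents that add atoms: tert-butyllithium CC(C)(C)[Li]
Why: Lithium–iodine exchange on the primary neopentyl iodide is fast at −78 °C and runs through an iodine ate complex, not a free radical, so the homoallylic carbon is not scrambled, the second equivalent of t-BuLi destroys the tert-butyl iodide, and the alkyllithium, which has no β-hydrogen, is stable enough in the cold to be divided between steps 17 and 23.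

Step 17
Reactants: 21 alkyllithium; 20 tosylhydrazone
Product: 24 ring-D sulfone of unit B, via N-silyl tosylhydrazone 22 (not isolated), via seco-ring-D diene 23 (not isolated)
Conditions: 20, TBSOTf, Et3N, THF, −78 °C; add 21 (Et2O–pentane), −78 °C; AcOH, CF3CH2OH, −78 to 23 °C; then PhMe (high dilution), Et3B (cat.), air, 23 °C
Reagents that add atoms: none
Why: Proposed new method: the neopentyl alkyllithium 21 (no β-hydrogen) adds to the C=N of 22 (no α-hydrogen), and acid then expels p-toluenesulfinic acid and N2, which makes C15–C16 as a plain CH2–CH2 link (closest known type: reductive coupling of alkyllithiums with N-silyl sulfonylhydrazones). The sulfinic acid set free is then the chain carrier: the sulfonyl radical adds reversibly to the exocyclic C27 of 23, the tertiary C13 radical closes ring D by 6-exo-trig attack on C18 of the ring-E alkene, and the C19 radical takes hydrogen back from the sulfinic acid (closest known type: sulfonyl-radical addition–cyclisation of 1,6- and 1,7-dienes). C18 is controlled by the tether: C16 sits on the quaternary C17, so the radical reaches C18 on the face that carries C16 and the D/E fusion becomes cis (17-CH3 and 18-H syn). C13 is controlled by a chair transition state in which the tether leaves C14 equatorially and the new C13–C18 bond is equatorial, which places the sulfonylmethyl group axial and anti to the axial 14β-methyl (trans C/D fusion). The step needs addition to C=N ahead of the ester (secured by the fully substituted C20 beside the ester and by −78 °C) and ring closure ahead of hydrogen transfer to the C13 radical (secured by high dilution, the gem-dialkyl effect of C14 and C17, and the reversible sulfonyl addition).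

Step 18
Reactants: 24 sulfone
Product: 25 unit B dimethyl ether
Conditions: Na(Hg), Na2HPO4, MeOH–THF, −20 °C
Reagents that add atoms: none
Why: Reductive desulfonylation by electron transfer turns the sulfonylmethyl group into the 13α-methyl group; esters and aryl ethers are inert.

Step 19
Reactants: 26 3-methylcyclohex-2-en-1-one
Product: 28 (R)-3-methyl-3-vinylcyclohex-1-enyl triflate, via magnesium enolate 27 (not isolated)
Conditions: H2C=CHMgBr, Cu(OTf)2 (cat.), chiral imidazolinium salt (carbene ligand precursor, cat.), Et2O, −30 °C; then PhNTf2, THF, −78 to 0 °C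
Reagents that add atoms: vinylmagnesium bromide C=C[Mg]Br; N-phenyl-bis(trifluoromethanesulfonimide) O=S(=O)(N(c1ccccc1)S(=O)(=O)C(F)(F)F)C(F)(F)F
Why: Copper-catalysed asymmetric conjugate addition creates the quaternary C17 under ligand control, and the enolate is trapped regiospecifically as the C18=C19 enol triflate.

Step 20
Reactants: 28 enol triflate
Product: 29 methyl (R)-3-methyl-3-vinylcyclohex-1-ene-1-carboxylate
Conditions: Pd(OAc)2 (cat.), dppp, CO (1 atm), MeOH, Et3N, DMF, 60 °C
Reagents that add atoms: carbon monoxide [C-]#[O+]; methanol CO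
Why: Palladium-catalysed methoxycarbonylation of an enol triflate.

Step 21
Reactants: 29 vinyl enoate
Product: 30 methyl (S)-3-formyl-3-methylcyclohex-1-ene-1-carboxylate
Conditions: K2OsO4·2H2O (cat.), NaIO4, 2,6-lutidine, dioxane–H2O, 23 °C
Reagents that add atoms: sodium periodate [Na+].[O-]I(=O)(=O)=O
Why: Lemieux–Johnson cleavage; the monosubstituted vinyl group is dihydroxylated far faster than the conjugated trisubstituted enoate.

Step 22
Reactants: 30 aldehyde
Product: 31 tosylhydrazone of ring E (unit C)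
Conditions: TsNHNH2, MeOH, 23 °C
Reagents that add atoms: 4-methylbenzenesulfonohydrazide Cc1ccc(cc1)S(=O)(=O)NN
Why: Condensation of an aldehyde that has no α-hydrogen to the sulfonylhydrazone.

Step 23
Reactants: 21 alkyllithium; 31 tosylhydrazone
Product: 35 ring-D sulfone of unit C, via alkylcerium dichloride 32 (not isolated), via N-silyl tosylhydrazone 33 (not isolated), via seco-ring-D diene 34 (not isolated)
Conditions: 31, TBSOTf, Et3N, THF, −78 °C; 21 (Et2O–pentane), CeCl3, THF, −78 °C; mix, −78 °C; AcOH, CF3CH2OH, −78 to 23 °C; then PhMe (high dilution), Et3B (cat.), air, 23 °C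
Reagents that add atoms: none
Why: Proposed new method: same one-pot logic as step 17 (closest known types: reductive alkyllithium–sulfonylhydrazone coupling, organocerium addition to hydrazones, sulfonyl-radical diene cyclisation); the organocerium reagent adds to C=N and spares the enoate, and the C13 radical closes 6-exo by conjugate addition to C18 on the face of the C16 tether (cis D/E), with C13 set as in step 17.

Step 24
Reactants: 35 sulfone
Product: 36 unit C ester with 19-H (C19 epimers)
Conditions: Na(Hg), Na2HPO4, MeOH–THF, −20 °C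
Reagents that add atoms: none
Why: Reductive desulfonylation gives the 13α-methyl group; the saturated ester is inert.

Step 25
Reactants: 36 ester
Product: 38 unit C dimethyl ether, via lithium enolate 37 (not isolated)
Conditions: LiN(iPr)2, THF, −78 °C; MeI, DMPU, −78 to 0 °C
Reagents that add atoms: iodomethane CI
Why: Ester enolate alkylation; methyl iodide reaches C19 anti to the bulky C13 on the neighbouring C18, i.e. syn to 18-H, which gives 19β-CH3 and 19α-CO2CH3.

Step 26
Reactants: 38 unit C dimethyl ether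
Product: 39 unit C catechol
Conditions: BBr3, CH2Cl2, −78 to 0 °C
Reagents that add atoms: none
Why: Lewis-acid cleavage of both aryl methyl ethers; the tertiary methyl ester survives at low temperature.

Step 27
Reactants: 25 unit B dimethyl ether
Product: 40 unit B catechol
Conditions: BBr3, CH2Cl2, −78 to 0 °C
Reagents that add atoms: none
Why: Lewis-acid cleavage of both aryl methyl ethers; the tertiary methyl ester survives at low temperature.

Step 28
Reactants: 40 catechol
Product: 41 bis-allyl ether
Conditions: allyl bromide, K2CO3, DMF, 23 °C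
Reagents that add atoms: allyl bromide C=CCBr
Why: Williamson allylation gives phenol protection that can later be removed under neutral conditions.

Step 29
Reactants: 41 bis-allyl ether
Product: 42 6,7-dehydro compound (styrene)
Conditions: DDQ, 1,4-dioxane, 80 °C
Reagents that add atoms: none
Why: DDQ dehydrogenation: hydride leaves the benzylic C6 (para to the C2 oxygen) and H7 is then lost; C9 is quaternary, so ring B cannot aromatise further and 8α-H is kept.

Step 30
Reactants: 42 styrene
Product: 43 6α,7α-epoxide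
Conditions: dimethyldioxirane, acetone, −20 °C
Reagents that add atoms: dimethyldioxirane CC1(C)OO1
Why: Neutral epoxidation of the electron-rich styrene from the α face, away from the axial 9β- and 14β-methyl groups; the allyl ether alkenes react far more slowly.

Step 31
Reactants: 43 epoxide; 39 unit C catechol
Product: 44 6β-aryloxy-7α-ol
Conditions: Cs2CO3, DMF, 60 °C, Ar
Reagents that add atoms: none
Why: SN2 opening of the benzylic epoxide at C6 by the less hindered phenoxide (oxygen on C2 of 39, next to C1–H) with inversion gives the 6β-aryl ether and leaves the 7α-hydroxyl.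

Step 32
Reactants: 44 hydroxy ether
Product: 45 B–C dioxane, bis-allyl ether
Conditions: PPh3, DIAD, PhMe, 0 to 60 °C
Reagents that add atoms: none
Why: Intramolecular Mitsunobu etherification: the remaining phenol (oxygen on C3 of unit C) displaces the activated equatorial 7α-oxygen with inversion, closing the cis-fused dioxane with 6β,7β oxygens; anti-periplanar elimination is not available to the equatorial leaving group.

Step 33
Reactants: 45 bis-allyl ether
Product: 46 B–C dimer catechol
Conditions: Pd(PPh3)4 (cat.), morpholine, THF, 23 °C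
Reagents that add atoms: none
Why: Tsuji–Trost deallylation under neutral conditions leaves the benzylic aryl ether at C6 untouched.

Step 34
Reactants: 47 pristimerin
Product: 48 pristimerin 3-O-triisopropylsilyl ether
Conditions: TIPSOTf, 2,6-lutidine, CH2Cl2, −78 °C
Reagents that add atoms: triisopropylsilyl triflate CC(C)[Si](OS(=O)(=O)C(F)(F)F)(C(C)C)C(C)C
Why: O-silylation of the enolic 3-hydroxyl gives a more electron-rich C3=C4 dienophile with a bulky group on C3.

Step 35
Reactants: 46 dimer catechol; 48 silyl enol ether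
Product: 51 target, via o-quinone 49 (not isolated), via silyl ketal 50 (not isolated)
Conditions: 46, Ag2O, Na2SO4, PhH, 23 °C; filter; 48, PhMe, 23 to 50 °C; then TBAF, AcOH, THF, 0 °C
Reagents that add atoms: none
Why: Inverse-demand hetero-Diels–Alder reaction of the o-quinone (O=C2–C3=O of unit B) with the silyl enol ether C3=C4 adds suprafacially (cis dioxane) on the α face, away from the axial 9β-methyl, and the bulky silyloxy carbon C3 pairs with the unhindered quinone oxygen on C2 so that C4 bonds to the oxygen on C3; fluoride then frees the hemiketal.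

**Compound list**
1 | 2,3-dimethoxytoluene | COc1cccc(C)c1OC | starting material
2 | 1-(chloromethyl)-3,4-dimethoxy-2-methylbenzene | COc1ccc(CCl)c(C)c1OC | intermediate
3 | geranyl chloride, (2E)-1-chloro-3,7-dimethylocta-2,6-diene | CC(C)=CCC/C(C)=C/CCl | starting material
4 | (3,4-dimethoxy-2-methylbenzyl)magnesium chloride | COc1ccc(C[Mg]Cl)c(C)c1OC | intermediate
5 | 1-[(3E)-4,8-dimethylnona-3,7-dien-1-yl]-3,4-dimethoxy-2-methylbenzene | COc1ccc(CC/C=C(\C)CCC=C(C)C)c(C)c1OC | intermediate
6 | (2E,6E)-9-(3,4-dimethoxy-2-methylphenyl)-2,6-dimethylnona-2,6-dien-1-ol | COc1ccc(CC/C=C(\C)CC/C=C(\C)CO)c(C)c1OC | intermediate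
7 | [(2R,3R)-3-[(3E)-6-(3,4-dimethoxy-2-methylphenyl)-3-methylhex-3-en-1-yl]-2-methyloxiran-2-yl]methanol | COc1ccc(CC/C=C(\C)CC[C@H]2O[C@]2(C)CO)c(C)c1OC | intermediate
8 | tert-butyldimethylsilyl ether of 7 | COc1ccc(CC/C=C(\C)CC[C@H]2O[C@]2(C)CO[Si](C)(C)C(C)(C)C)c(C)c1OC | intermediate
9 | ABC tricycle: 2,3-dimethoxy-4-methyl aromatic ring A, 8α-H, 9β-CH3, 13β-OH, 14β-CH3, 14α-CH2OTBS | COc1cc2c(c(C)c1OC)CC[C@H]1[C@@]2(C)CC[C@@H](O)[C@]1(C)CO[Si](C)(C)C(C)(C)C | intermediate
10 | 13-ketone of 9 | COc1cc2c(c(C)c1OC)CC[C@H]1[C@@]2(C)CCC(=O)[C@]1(C)CO[Si](C)(C)C(C)(C)C | intermediate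
11 | 13-methylene analogue (14α-CH2OTBS) | COc1cc2c(c(C)c1OC)CC[C@H]1[C@@]2(C)CCC(=C)[C@]1(C)CO[Si](C)(C)C(C)(C)C | intermediate
12 | 13-methylene tricycle with 14α-CH2OH | COc1cc2c(c(C)c1OC)CC[C@H]1[C@@]2(C)CCC(=C)[C@]1(C)CO | intermediate
13 | 13-methylene tricycle with 14α-CH2I (ABC iodide) | COc1cc2c(c(C)c1OC)CC[C@H]1[C@@]2(C)CCC(=C)[C@]1(C)CI | intermediate
14 | 1,4-dimethylcyclohexa-1,3-diene | CC1=CC=C(C)CC1 | starting material
15 | vinylene carbonate (1,3-dioxol-2-one) | O=C1OC=CO1 | starting material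
16 | meso cyclic carbonate of cis-1,4-dimethylbicyclo[2.2.2]oct-5-ene-2,3-diol (oxygens syn to the C=C bridge) | C[C@]12CC[C@](C)(C=C1)[C@@H]3OC(=O)O[C@H]23 | intermediate
17 | meso cis-1,4-dimethylbicyclo[2.2.2]oct-5-ene-2,3-diol | C[C@]12CC[C@](C)(C=C1)[C@H](O)[C@@H]2O | intermediate
18 | 3-hydroxy-1,4-dimethylbicyclo[2.2.2]oct-5-en-2-one, enantiomer with the carbonyl beside the bridgehead that becomes C20 | C[C@]12CC[C@](C)(C=C1)C(=O)[C@@H]2O | intermediate
19 | methyl (1R,4S)-4-formyl-1,4-dimethylcyclohex-2-ene-1-carboxylate (formyl and ester cis) | O=C[C@]1(C)C=C[C@](C)(C(=O)OC)CC1 | intermediate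
20 | N-tosylhydrazone of 19 | Cc1ccc(cc1)S(=O)(=O)N/N=C/[C@]1(C)C=C[C@](C)(C(=O)OC)CC1 | intermediate
21 | alkyllithium from 13 (14α-CH2Li), cold solution in Et2O–pentane | COc1cc2c(c(C)c1OC)CC[C@H]1[C@@]2(C)CCC(=C)[C@]1(C)C[Li] | intermediate
22 | N-tert-butyldimethylsilyl N-tosylhydrazone of 19 | Cc1ccc(cc1)S(=O)(=O)N(/N=C/[C@]1(C)C=C[C@](C)(C(=O)OC)CC1)[Si](C)(C)C(C)(C)C | intermediate
23 | seco-ring-D diene of unit B: ABC tricycle joined through C15H2–C16H2 to ring E; 13-methylene and C18=C19 alkene | COc1cc2c(c(C)c1OC)CC[C@H]1[C@@]2(C)CCC(=C)[C@]1(C)CC[C@]1(C)C=C[C@](C)(C(=O)OC)CC1 | intermediate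
24 | unit B pentacycle with 13α-CH2SO2(p-tolyl) in place of the 13α-methyl; 8α-H, 9β-, 14β-, 17β-CH3, 18β-H, 20β-CH3, 20α-CO2CH3 | COc1cc2c(c(C)c1OC)CC[C@H]1[C@@]2(C)CC[C@@]2(CS(=O)(=O)c3ccc(C)cc3)[C@@H]3C[C@](C)(C(=O)OC)CC[C@]3(C)CC[C@]12C | intermediate
25 | unit B dimethyl ether: methyl 2,3-dimethoxy-24-norfriedela-1,3,5(10)-trien-29-oate (8α-H) | COc1cc2c(c(C)c1OC)CC[C@H]1[C@@]2(C)CC[C@@]2(C)[C@@H]3C[C@](C)(C(=O)OC)CC[C@]3(C)CC[C@]12C | intermediate
26 | 3-methylcyclohex-2-en-1-one | CC1=CC(=O)CCC1 | starting material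
27 | bromomagnesium enolate of (S)-3-methyl-3-vinylcyclohexanone (C18=C19 enolate) | C=C[C@@]1(C)CCCC(O[Mg]Br)=C1 | intermediate
28 | (R)-3-methyl-3-vinylcyclohex-1-en-1-yl trifluoromethanesulfonate | C=C[C@@]1(C)CCCC(OS(=O)(=O)C(F)(F)F)=C1 | intermediate
29 | methyl (R)-3-methyl-3-vinylcyclohex-1-ene-1-carboxylate | C=C[C@@]1(C)CCCC(C(=O)OC)=C1 | intermediate
30 | methyl (S)-3-formyl-3-methylcyclohex-1-ene-1-carboxylate | O=C[C@@]1(C)CCCC(C(=O)OC)=C1 | intermediate
31 | N-tosylhydrazone of 30 | Cc1ccc(cc1)S(=O)(=O)N/N=C/[C@@]1(C)CCCC(C(=O)OC)=C1 | intermediate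
32 | alkylcerium dichloride from 21 | COc1cc2c(c(C)c1OC)CC[C@H]1[C@@]2(C)CCC(=C)[C@]1(C)C[Ce](Cl)Cl | intermediate
33 | N-tert-butyldimethylsilyl N-tosylhydrazone of 30 | Cc1ccc(cc1)S(=O)(=O)N(/N=C/[C@@]1(C)CCCC(C(=O)OC)=C1)[Si](C)(C)C(C)(C)C | intermediate
34 | seco-ring-D diene of unit C: ABC tricycle joined through C15H2–C16H2 to the ring-E enoate | COc1cc2c(c(C)c1OC)CC[C@H]1[C@@]2(C)CCC(=C)[C@]1(C)CC[C@@]1(C)CCCC(C(=O)OC)=C1 | intermediate
35 | unit C pentacycle with 13α-CH2SO2(p-tolyl), 19-H and 19-CO2CH3 (C19 epimers) | COc1cc2c(c(C)c1OC)CC[C@H]1[C@@]2(C)CC[C@@]2(CS(=O)(=O)c3ccc(C)cc3)[C@H]3[C@](C)(CCCC3C(=O)OC)CC[C@]12C | intermediate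
36 | unit C pentacycle with 13α-CH3, 19-H and 19-CO2CH3 (C19 epimers) | COc1cc2c(c(C)c1OC)CC[C@H]1[C@@]2(C)CC[C@@]2(C)[C@H]3[C@](C)(CCCC3C(=O)OC)CC[C@]12C | intermediate
37 | lithium ester enolate of 36 | COc1cc2c(c(C)c1OC)CC[C@H]1[C@@]2(C)CC[C@@]2(C)[C@H]3[C@](C)(CCCC3=C(OC)O[Li])CC[C@]12C | intermediate
38 | unit C dimethyl ether (19β-CH3, 19α-CO2CH3) | COc1cc2c(c(C)c1OC)CC[C@H]1[C@@]2(C)CC[C@@]2(C)[C@H]3[C@](C)(CCC[C@@]3(C)C(=O)OC)CC[C@]12C | intermediate
39 | unit C catechol (2,3-diol) | Oc1cc2c(c(C)c1O)CC[C@H]1[C@@]2(C)CC[C@@]2(C)[C@H]3[C@](C)(CCC[C@@]3(C)C(=O)OC)CC[C@]12C | intermediate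
40 | unit B catechol (2,3-diol, ring B saturated) | Oc1cc2c(c(C)c1O)CC[C@H]1[C@@]2(C)CC[C@@]2(C)[C@@H]3C[C@](C)(C(=O)OC)CC[C@]3(C)CC[C@]12C | intermediate
41 | unit B 2,3-bis(allyl) ether | C=CCOc1cc2c(c(C)c1OCC=C)CC[C@H]1[C@@]2(C)CC[C@@]2(C)[C@@H]3C[C@](C)(C(=O)OC)CC[C@]3(C)CC[C@]12C | intermediate
42 | unit B bis(allyl) ether with C6=C7 double bond (8α-H) | C=CCOc1cc2c(c(C)c1OCC=C)C=C[C@H]1[C@@]2(C)CC[C@@]2(C)[C@@H]3C[C@](C)(C(=O)OC)CC[C@]3(C)CC[C@]12C | intermediate
43 | 6α,7α-epoxide of 42 | C=CCOc1cc2c(c(C)c1OCC=C)[C@H]3O[C@H]3[C@H]1[C@@]2(C)CC[C@@]2(C)[C@@H]3C[C@](C)(C(=O)OC)CC[C@]3(C)CC[C@]12C | intermediate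
44 | 6β-aryloxy-7α-ol: unit B C6 bound to the C2 oxygen of unit C; C3 hydroxyl of unit C free | C=CCOc1cc2c(c(C)c1OCC=C)[C@H](Oc1cc3c(c(C)c1O)CC[C@H]1[C@@]3(C)CC[C@@]3(C)[C@H]4[C@](C)(CCC[C@@]4(C)C(=O)OC)CC[C@]13C)[C@@H](O)[C@H]1[C@@]2(C)CC[C@@]2(C)[C@@H]3C[C@](C)(C(=O)OC)CC[C@]3(C)CC[C@]12C | intermediate
45 | B–C dimer with cis-fused 6β,7β-dioxane, unit B as bis(allyl) ether | C=CCOc1cc2c(c(C)c1OCC=C)[C@@H]5Oc6cc7c(c(C)c6O[C@@H]5[C@H]5[C@@]2(C)CC[C@@]6(C)[C@@H]8C[C@](C)(C(=O)OC)CC[C@]8(C)CC[C@]56C)CC[C@H]5[C@@]7(C)CC[C@@]6(C)[C@H]7[C@](C)(CCC[C@@]7(C)C(=O)OC)CC[C@]56C | intermediate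
46 | B–C dimer catechol | Oc1cc2c(c(C)c1O)[C@@H]5Oc6cc7c(c(C)c6O[C@@H]5[C@H]5[C@@]2(C)CC[C@@]6(C)[C@@H]8C[C@](C)(C(=O)OC)CC[C@]8(C)CC[C@]56C)CC[C@H]5[C@@]7(C)CC[C@@]6(C)[C@H]7[C@](C)(CCC[C@@]7(C)C(=O)OC)CC[C@]56C | intermediate
47 | pristimerin | COC(=O)[C@]1(C)CC[C@]2(C)CC[C@]3(C)C4=CC=C5C(=CC(=O)C(O)=C5C)[C@]4(C)CC[C@@]3(C)[C@@H]2C1 | starting material
48 | pristimerin 3-O-triisopropylsilyl ether | COC(=O)[C@]1(C)CC[C@]2(C)CC[C@]3(C)C4=CC=C5C(=CC(=O)C(O[Si](C(C)C)(C(C)C)C(C)C)=C5C)[C@]4(C)CC[C@@]3(C)[C@@H]2C1 | intermediate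
49 | B–C dimer 2,3-o-quinone (unit B ring A) | O=C1C=C2C(=C(C)C1=O)[C@@H]5Oc6cc7c(c(C)c6O[C@@H]5[C@H]5[C@@]2(C)CC[C@@]6(C)[C@@H]8C[C@](C)(C(=O)OC)CC[C@]8(C)CC[C@]56C)CC[C@H]5[C@@]7(C)CC[C@@]6(C)[C@H]7[C@](C)(CCC[C@@]7(C)C(=O)OC)CC[C@]56C | intermediate
50 | target with the unit A C3 hydroxyl as triisopropylsilyl ether (silyl aryl ketal) | COC(=O)[C@]1(C)CC[C@]2(C)CC[C@]3(C)C4=CC=C5C(=CC(=O)[C@@]6(O[Si](C(C)C)(C(C)C)C(C)C)Oc7cc8c(c(C)c7O[C@@]56C)[C@@H]5Oc6cc7c(c(C)c6O[C@@H]5[C@H]5[C@@]8(C)CC[C@@]6(C)[C@@H]8C[C@](C)(C(=O)OC)CC[C@]8(C)CC[C@]56C)CC[C@H]5[C@@]7(C)CC[C@@]6(C)[C@H]7[C@](C)(CCC[C@@]7(C)C(=O)OC)CC[C@]56C)[C@]4(C)CC[C@@]3(C)[C@@H]2C1 | intermediate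
51 | CNP0039487.1 | COC(=O)[C@]1(C)CC[C@]2(C)CC[C@]3(C)C4=CC=C5C(=CC(=O)[C@@]6(O)Oc7cc8c(c(C)c7O[C@@]56C)[C@@H]5Oc6cc7c(c(C)c6O[C@@H]5[C@H]5[C@@]8(C)CC[C@@]6(C)[C@@H]8C[C@](C)(C(=O)OC)CC[C@]8(C)CC[C@]56C)CC[C@H]5[C@@]7(C)CC[C@@]6(C)[C@H]7[C@](C)(CCC[C@@]7(C)C(=O)OC)CC[C@]56C)[C@]4(C)CC[C@@]3(C)[C@@H]2C1 | target

**Totals**
Total step count: 35. Longest linear sequence: 21 steps (steps 1–10, 16–18, 27–33, 35).

**Steps most likely to fail**

Step 17. Hydrogen transfer from the sulfinic acid to the tertiary C13 radical may outrun the slow 6-exo closure onto the unactivated, doubly neopentyl ring-E alkene, or the sulfinic acid may disproportionate before the chain is established. Fallback: set out from 21 and 20, stop the sequence after the acetic acid/trifluoroethanol stage and isolate diene 23 (the reductive alkyllithium–sulfonylhydrazone coupling alone, which passes through 22). Then close ring D in a separate operation by a metal-hydride hydrogen-atom-transfer reductive radical cyclisation under hydrogenation-type conditions (Mn(dpm)3, PhSiH3, t-BuOOH, i-PrOH). Hydrogen-atom transfer to C27 gives the C13 radical with no sulfinic acid present, the radical closes 6-exo on C18, and a second hydrogen-atom transfer quenches the C19 radical. This turns the exocyclic methylene directly into the 13α-methyl group and rejoins the route at 25; no compound outside the list arises.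

Step 23. The organometallic reagent may attack the enoate instead of the hydrazone, and the sulfinate may add to the enoate in conjugate fashion before the radical chain starts. Fallback: set out from 21, quench it with B(OiPr)3 and hydrolyse with aqueous HCl to the neopentyl boronic acid F1. Join boronic acid F1 to tosylhydrazone 31 by the metal-free reductive coupling of sulfonylhydrazones with boronic acids (K2CO3, dioxane, 110 °C) to give diene 34. Close ring D by the iron-hydride reductive olefin coupling onto the enoate (Fe(acac)3, PhSiH3, EtOH), which gives 36 and rejoins the route there.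

Step 35. The cycloaddition may pair the quinone oxygens with C3 and C4 the other way round, or approach the β face of ring A. Fallback: set out from 46 and 47 and build the two C–O bonds one after the other. Cap the less hindered phenol (oxygen on C2 of unit B) as its silyl ether, mono-silyl dimer F2 (TBSCl, imidazole). Brominate pristimerin at C4 to the 4-bromo-2,3-dione F3 (NBS). Join the free, hindered phenol of F2 to C4 of F3 by silver-assisted etherification (Ag2CO3) to the aryl ether F4. Fluoride then frees the second phenol, which closes the hemiketal on the C3 ketone and returns to the route at 51.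

**Further compounds**
F0 | step 17 | none | none
F1 | step 23 | boronic acid of the ABC tricycle (14α-CH2B(OH)2, 13-methylene) | COc1cc2c(c(C)c1OC)CC[C@H]1[C@@]2(C)CCC(=C)[C@]1(C)CB(O)O
F2 | step 35 | B–C dimer with the unit B C2 oxygen as tert-butyldimethylsilyl ether and the C3 hydroxyl free | CC(C)(C)[Si](C)(C)Oc1cc2c(c(C)c1O)[C@@H]5Oc6cc7c(c(C)c6O[C@@H]5[C@H]5[C@@]2(C)CC[C@@]6(C)[C@@H]8C[C@](C)(C(=O)OC)CC[C@]8(C)CC[C@]56C)CC[C@H]5[C@@]7(C)CC[C@@]6(C)[C@H]7[C@](C)(CCC[C@@]7(C)C(=O)OC)CC[C@]56C
F3 | step 35 | 4-bromo-2,3-dioxo derivative of pristimerin (C4 configuration not fixed) | COC(=O)[C@]1(C)CC[C@]2(C)CC[C@]3(C)C4=CC=C5C(=CC(=O)C(=O)C5(C)Br)[C@]4(C)CC[C@@]3(C)[C@@H]2C1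
F4 | step 35 | aryl ether between C4 of the unit A 2,3-dione (4α-O, 4β-CH3) and the C3 oxygen of unit B in F2 | CC(C)(C)[Si](C)(C)Oc1cc2c(c(C)c1O[C@]3(C)C(=O)C(=O)C=C4C3=CC=C3[C@@]4(C)CC[C@@]4(C)[C@@H]9C[C@](C)(C(=O)OC)CC[C@]9(C)CC[C@]34C)[C@@H]5Oc6cc7c(c(C)c6O[C@@H]5[C@H]5[C@@]2(C)CC[C@@]6(C)[C@@H]8C[C@](C)(C(=O)OC)CC[C@]8(C)CC[C@]56C)CC[C@H]5[C@@]7(C)CC[C@@]6(C)[C@H]7[C@](C)(CCC[C@@]7(C)C(=O)OC)CC[C@]56C
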